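**Retrosynthetic overview**

1. Numbering follows 2,11-cyclised cembranoids (C1/C10 ring fusion, C2 and C9 ether carbons, C3 lactone carbinol, C6=C7, C11 butyrate carbon, C14–C15–C16 lactone arm). Target ⇒ C11 butyrylation, C16/C3–OH lactonisation, hydroboration of a C14 isopropenyl group and C6=C7 ring-closing metathesis ⇒ a 2,5-cis-disubstituted hexahydroisobenzofuran diol.
2. Its C9 methallyl group and its C11 oxygen both come from the carboxyl groups of a geminal C9 diester: the carboxyl cis to C11 delivers the C11–O bond by iodolactonisation and is then exchanged for methallyl by decarboxylative radical allylation.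
3. Key disconnection: the tetrahydrofuran O–C2–C1–C10–C9 ⇐ ring contraction of the six-membered 3,6-dihydro-2H-pyran ring O–C2–C1–C10=C11–C12 of a 2-oxabicyclo[2.2.2]oct-5-ene, by oxonium ylide formation from a diazomalonate tethered through O–C3 and [2,3]-shift (C9–C10 formed, C12–O broken). Enabling feature: in this bridged allylic ether the ring oxygen and the remote alkene carbon C10 face each other 1,4 across the boat, and the C3 substituent on C2 points to the C10=C11 bridge.
4. The bicyclic ether ⇐ (R)-carvone + (S)-2-methylglycidal: aldol addition, intramolecular oxa-Michael addition with enolate triflation, triflate reduction, allyl opening of the epoxide.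
5. Order of rings: cyclohexene (carvone) → dihydropyran (oxa bridge) → tetrahydrofuran by contraction, together with a temporary dioxanone → temporary γ-lactone → oxonene → ε-lactone.

Key step: step 8

Remark: the absolute configuration derives from (R)-carvone (C14) and (R)-2-methylglycidol (C3), both taken as commercial enantiopure materials; every other centre is set relative to these.

**Route**

Step 1
Reactants: 1 (R)-2-methylglycidol
Product: 2 (S)-2-methyloxirane-2-carbaldehyde
Conditions: Dess–Martin periodinane, pyridine, CH2Cl2, 0 °C to rt; short-path distillation, used at once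
Reagents that add atoms: none
Why: Dess–Martin oxidation of the primary epoxy alcohol should stop at the non-enolisable epoxy aldehyde; the quaternary centre (the later C3) is not touched and only its descriptor changes.

Step 2
Reactants: 3 (R)-(−)-carvone; 2 (S)-2-methyloxirane-2-carbaldehyde
Product: 5 epoxy aldol adduct, via lithium dienolate 4 (not isolated)
Conditions: LiN(iPr)2, THF, −78 °C; then 2, −78 °C; AcOH quench at −78 °C
Reagents that add atoms: none
Why: Aldol addition of the kinetic cross-conjugated dienolate (deprotonation at C6 of carvone) through a chair Zimmerman–Traxler transition state on the face anti to the isopropenyl group should set C1 trans to C14 and, as the anti aldol, C2; the weak facial bias of the α-quaternary aldehyde is expected to be overridden.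

Step 3
Reactants: 5 epoxy aldol adduct
Product: 8 bicyclic enol triflate, via potassium alkoxide 6 (not isolated), via bicyclic potassium enolate 7 (not isolated)
Conditions: KN(SiMe3)2 (1.1 equiv), THF, −78 to −20 °C; then PhNTf2, −78 to 0 °C
Reagents that add atoms: N-phenylbis(trifluoromethanesulfonimide) O=S(=O)(N(c1ccccc1)S(=O)(=O)C(F)(F)F)C(F)(F)F
Why: Intramolecular oxa-Michael addition (the oxygen counterpart of the second step of a double Michael annulation of carvone enolates) of the alkoxide to the enone β-carbon C12 across the ring closes the 2-oxabicyclo[2.2.2]octane and sets C12 on the face of the side chain; the enolate, more stable than the alkoxide, is trapped by O-triflation as the only possible enol triflate (C1 is a bridgehead), and Payne rearrangement is blocked because it would need substitution at the fully substituted epoxide carbon.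

Step 4
Reactants: 8 bicyclic enol triflate
Product: 9 bicyclic epoxy alkene
Conditions: Pd(PPh3)4 (5 mol%), LiCl, Bu3SnH, THF, 50 °C
Reagents that add atoms: none
Why: Palladium-catalysed hydride reduction of the enol triflate (oxidative addition, tin-to-palladium hydride transfer, reductive elimination) removes the C10 oxygen and leaves the C10=C11 alkene; no stereocentre is touched.

Step 5
Reactants: 9 bicyclic epoxy alkene
Product: 10 bicyclic tertiary alcohol
Conditions: CH2=CHCH2MgBr, CuI (10 mol%), THF, −40 to −10 °C; aqueous NH4Cl
Reagents that add atoms: allylmagnesium bromide C=CC[Mg]Br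
Why: Copper-catalysed Grignard opening of the 2,2-disubstituted epoxide at its methylene carbon (SN2) installs the but-3-enyl chain and frees the tertiary C3 alcohol with C3 unchanged.

Step 6
Reactants: 10 bicyclic tertiary alcohol
Product: 11 mixed methyl malonate
Conditions: methyl malonyl chloride, Et3N, CH2Cl2, 0 °C
Reagents that add atoms: methyl 3-chloro-3-oxopropanoate COC(=O)CC(Cl)=O
Why: Acylation of the hindered tertiary alcohol should proceed through (methoxycarbonyl)ketene, formed from the acid chloride and the amine, which adds even to tertiary alcohols.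

Step 7
Reactants: 11 mixed methyl malonate
Product: 12 diazomalonate
Conditions: 4-acetamidobenzenesulfonyl azide, Et3N, MeCN, rt
Reagents that add atoms: 4-acetamidobenzenesulfonyl azide CC(=O)Nc1ccc(cc1)S(=O)(=O)N=[N+]=[N-]
Why: Regitz diazo transfer to the doubly activated malonate methylene.

Step 8
Reactants: 12 diazomalonate
Product: 14 bridged lactone ester, via oxonium ylide 13 (not isolated)
Conditions: Cu(hfacac)2 (5 mol%), ClCH2CH2Cl, reflux, slow addition of 12 (high dilution)
Reagents that add atoms: none
Why: Proposed new method: the copper carbene formed from 12 is captured by the bridging ether oxygen to give oxonium ylide 13, whose carbanion carbon C9 bonds to the remote alkene carbon C10 while the bridgehead C12–O bond breaks, a [2,3]-sigmatropic shift through a five-membered envelope transition state that contracts the six-membered dihydropyran ring O–C2–C1–C10=C11–C12 to the tetrahydrofuran O–C2–C1–C10–C9 and moves the alkene to C11=C12. The closest known reaction types are the copper- or rhodium-catalysed intramolecular oxonium ylide formation/[2,3]-rearrangement of allyl ethers and the ring-contracting [2,3]-shift of cyclic allylic ammonium ylides; new is the bridged bicyclic allylic ether as substrate. Ring closures: the 1,4-dioxan-2-one ring closes by attack of an oxygen lone pair on the electrophilic carbene carbon (six-membered ring through the s-cis ester), and the tetrahydrofuran arises by the suprafacial 1,3-transposition, C9 being delivered to C10 on the face that the oxygen leaves. Stereocontrol: this suprafaciality sets C10 cis to C2 (cis ring fusion), and at the quaternary C9 the tether holds the lactone carbonyl on the face of C3, which forces the free CO2Me onto the face of C11. The step needs ylide formation to win over C–H insertion at C2–H and cyclopropanation, and the [2,3]- over the [1,2]-shift; an electrophilic copper catalyst, the endo position of C3 that holds the carbene over the C10=C11 bridge, the proximity of oxygen and C10 across the boat and the release of bicyclic strain should secure this.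

Step 9
Reactants: 14 bridged lactone ester
Product: 16 iodolactone acid, via dilithium malonate 15 (not isolated)
Conditions: LiOH (2.1 equiv), THF/H2O, 40 °C; then I2, 0 °C, dark; then 1 M HCl
Reagents that add atoms: lithium hydroxide [Li+].[OH-]; iodine II
Why: Saponification opens the bridged lactone and the methyl ester; iodolactonisation then sets C11, because the iodonium forms on the open convex face of C11=C12 and only the carboxylate cis to C11 can reach, attacking the tertiary carbon anti in a 5-exo closure (oxygen cis to C9, methyl cis to H10, a relationship an external reagent would not give).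

Step 10
Reactants: 16 iodolactone acid
Product: 18 γ-lactone, via deiodinated half-acid 17 (not isolated)
Conditions: Bu3SnH, AIBN, toluene, 80 °C; then 110 °C
Reagents that add atoms: none
Why: Radical chain reduction with tin hydride removes the C12 iodide, and the malonic half-acid then loses CO2 thermally through the lactone enol, which can only be reprotonated at C9 on the convex face because the cis-fused γ-lactone keeps its carbonyl on the face of C11.

Step 11
Reactants: 18 γ-lactone
Product: 20 methallyl diol, via cesium carboxylate 19 (not isolated)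
Conditions: CsOH·H2O (1.0 equiv), THF/H2O, rt, evaporation; then 2-methylallyl phenyl sulfone, Ir[dF(CF3)ppy]2(dtbbpy)PF6 (2 mol%), DMSO, blue LEDs, rt
Reagents that add atoms: 2-methylallyl phenyl sulfone CC(=C)CS(=O)(=O)c1ccccc1
Why: Photoredox decarboxylative radical allylation: oxidation of the α-alkoxy carboxylate by the excited iridium photocatalyst, loss of CO2, addition of the C9 radical to the allyl sulfone on the convex face anti to the cyclohexane ring and β-scission of sulfinate; the C9 configuration is therefore set here (methallyl cis to the C2 side chain) whatever it was before.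

Step 12
Reactants: 20 methallyl diol
Product: 21 oxonene diol
Conditions: second-generation Grubbs catalyst (10 mol%), CH2Cl2 (2 mM), 40 °C
Reagents that add atoms: none
Why: Ring-closing metathesis of the butenyl and methallyl groups held cis on the tetrahydrofuran closes the nine-membered oxonene; the ring admits only the Z (ring-cis) trisubstituted alkene, and the α-branched isopropenyl group should be too hindered to compete.

Step 13
Reactants: 21 oxonene diol
Product: 23 triol, via B-alkyl-9-BBN adduct 22 (not isolated)
Conditions: 9-BBN (excess), THF, 0 °C to rt; then NaOH, H2O2, 0 °C to rt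
Reagents that add atoms: hydrogen peroxide OO
Why: Hydroboration–oxidation with 9-BBN is selective for the 1,1-disubstituted alkene over the trisubstituted ring alkene; with H14 eclipsing the C=CH2 bond (allylic 1,3-strain model) the borane should add anti to the bulkier C1 flank, from the C13 side, which gives (15R), and the oxidation proceeds with retention.

Step 14
Reactants: 23 triol
Product: 25 hydroxy acid, via hydroxy aldehyde 24 (not isolated)
Conditions: TEMPO (20 mol%), PhI(OAc)2, MeCN/H2O, rt
Reagents that add atoms: water O
Why: Oxoammonium (TEMPO) oxidation in aqueous medium takes the primary alcohol through the aldehyde hydrate to the acid and should leave the tertiary alcohols, the alkene and the α-stereocentre untouched.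

Step 15
Reactants: 25 hydroxy acid
Product: 27 hydroxy ε-lactone, via mixed anhydride 26 (not isolated)
Conditions: 2,4,6-trichlorobenzoyl chloride, Et3N, THF, rt; then DMAP, toluene, 80 °C, high dilution
Reagents that add atoms: none
Why: Yamaguchi lactonisation: the DMAP-activated mixed anhydride is captured by the C3 hydroxyl, the only one within reach (the C11 hydroxyl lies trans-1,4 across the chair), closing the seven-membered lactone on a rigid scaffold.

Step 16
Reactants: 27 hydroxy ε-lactone
Product: 28 target butyrate
Conditions: butyric anhydride, DMAP, Et3N, CH2Cl2, 40 °C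
Reagents that add atoms: butyric anhydride CCCC(=O)OC(=O)CCC
Why: DMAP-catalysed acylation of the one remaining (tertiary, equatorial) alcohol at C11.

**Compound list**

1 | (R)-2-methylglycidol, (2R)-(2-methyloxiran-2-yl)methanol | C[C@@]1(CO)CO1 | starting material
2 | (S)-2-methyloxirane-2-carbaldehyde | C[C@@]1(C=O)CO1 | intermediate
3 | (R)-(−)-carvone, (5R)-2-methyl-5-(prop-1-en-2-yl)cyclohex-2-en-1-one | CC1=CC[C@@H](C(C)=C)CC1=O | starting material
4 | lithium dienolate of 3 (deprotonated at C6, cross-conjugated) | CC1=CC[C@@H](C(C)=C)C=C1[O-].[Li+] | intermediate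
5 | epoxy aldol adduct, (5R,6R)-6-{(S)-hydroxy[(2S)-2-methyloxiran-2-yl]methyl}-2-methyl-5-(prop-1-en-2-yl)cyclohex-2-en-1-one | CC1=CC[C@@H](C(C)=C)[C@H]([C@H](O)[C@]2(C)CO2)C1=O | intermediate
6 | potassium alkoxide of 5 | CC1=CC[C@@H](C(C)=C)[C@H]([C@H]([O-])[C@]2(C)CO2)C1=O.[K+] | intermediate
7 | bicyclic potassium enolate, potassium (1R,3S,4R,8R)-6-methyl-3-[(2S)-2-methyloxiran-2-yl]-8-(prop-1-en-2-yl)-2-oxabicyclo[2.2.2]oct-5-en-5-olate | CC1=C([O-])[C@@H]2[C@H](C(C)=C)C[C@H]1O[C@@H]2[C@]3(C)CO3.[K+] | intermediate
8 | bicyclic enol triflate, (1R,3S,4R,8R)-6-methyl-3-[(2S)-2-methyloxiran-2-yl]-8-(prop-1-en-2-yl)-2-oxabicyclo[2.2.2]oct-5-en-5-yl trifluoromethanesulfonate | CC1=C(OS(=O)(=O)C(F)(F)F)[C@@H]2[C@H](C(C)=C)C[C@H]1O[C@@H]2[C@]3(C)CO3 | intermediate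
9 | bicyclic epoxy alkene, (1R,3S,4R,8R)-6-methyl-3-[(2S)-2-methyloxiran-2-yl]-8-(prop-1-en-2-yl)-2-oxabicyclo[2.2.2]oct-5-ene (both the C3 and the C8 substituent point to the C5=C6 bridge) | CC1=C[C@@H]2[C@H](C(C)=C)C[C@H]1O[C@@H]2[C@]3(C)CO3 | intermediate
10 | bicyclic tertiary alcohol, (2S)-2-[(1R,3S,4R,8R)-6-methyl-8-(prop-1-en-2-yl)-2-oxabicyclo[2.2.2]oct-5-en-3-yl]hex-5-en-2-ol | CC1=C[C@@H]2[C@H](C(C)=C)C[C@H]1O[C@@H]2[C@@](C)(O)CCC=C | intermediate
11 | mixed methyl malonate (methyl malonate ester on the tertiary oxygen of 10) | CC1=C[C@@H]2[C@H](C(C)=C)C[C@H]1O[C@@H]2[C@@](C)(OC(=O)CC(=O)OC)CCC=C | intermediate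
12 | diazomalonate (methyl 2-diazomalonate ester of 10) | CC1=C[C@@H]2[C@H](C(C)=C)C[C@H]1O[C@@H]2[C@@](C)(OC(=O)C(=[N+]=[N-])C(=O)OC)CCC=C | intermediate
13 | oxonium ylide (ring oxygen of the bicycle bonded to the malonate carbon, closing a 1,4-dioxan-2-one ring) | CC1=C[C@@H]2[C@H](C(C)=C)C[C@H]1[O+]3[C@@H]2[C@](C)(CCC=C)OC(=O)[C-]3C(=O)OC | intermediate
14 | bridged lactone ester: cis-fused hexahydroisobenzofuran (C11=C12 alkene, C14 isopropenyl) whose C9 carries CO2Me cis to C11 and a carbonyl lactonised to the C3 oxygen; C3 bears methyl and but-3-enyl | CC1=CC[C@@H](C(C)=C)[C@H]2[C@@H]1[C@@]3(C(=O)OC)O[C@@H]2[C@](C)(CCC=C)OC3=O | intermediate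
15 | dilithium malonate (C9 dicarboxylate, free C3 hydroxyl) | CC1=CC[C@@H](C(C)=C)[C@H]2[C@@H]1C(C(=O)[O-])(C(=O)[O-])O[C@@H]2[C@@](C)(O)CCC=C.[Li+].[Li+] | intermediate
16 | iodolactone acid: γ-lactone from the C9 carboxyl cis to C11 onto C11 (oxygen cis to C9), iodine at C12 trans to the lactone oxygen, free CO2H at C9 | C[C@]12OC(=O)[C@@]3(C(=O)O)O[C@H]([C@@](C)(O)CCC=C)[C@H]([C@@H]13)[C@H](C(C)=C)C[C@@H]2I | intermediate
17 | deiodinated half-acid (16 with C12 as CH2) | C[C@]12OC(=O)[C@@]3(C(=O)O)O[C@H]([C@@](C)(O)CCC=C)[C@H]([C@@H]13)[C@H](C(C)=C)CC2 | intermediate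
18 | γ-lactone (C9–H on the convex face, lactone carbonyl on the face of C11) | C[C@]12OC(=O)[C@H]3O[C@H]([C@@](C)(O)CCC=C)[C@H]([C@@H]13)[C@H](C(C)=C)CC2 | intermediate
19 | cesium carboxylate (opened lactone, free tertiary C11 and C3 hydroxyls) | C[C@@]1(O)CC[C@@H](C(C)=C)[C@H]2[C@@H]1[C@@H](C(=O)[O-])O[C@@H]2[C@@](C)(O)CCC=C.[Cs+] | intermediate
20 | methallyl diol: cis-fused octahydroisobenzofuran with C9 2-methylallyl and C2 (S)-2-hydroxyhex-5-en-2-yl cis to each other and trans to the carbocycle, C11 tertiary alcohol, C14 isopropenyl | C[C@@]1(O)CC[C@@H](C(C)=C)[C@H]2[C@@H]1[C@H](CC(C)=C)O[C@@H]2[C@@](C)(O)CCC=C | intermediate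
21 | oxonene diol (tricyclic; (Z)-C6=C7) | C[C@@]1(O)CC[C@@H](C(C)=C)[C@H]2[C@@H]1[C@@H]1C/C(C)=C\CC[C@](C)(O)[C@H]2O1 | intermediate
22 | B-alkyl-9-BBN adduct (boron on the former CH2 of the isopropenyl group) | C[C@@]1(O)CC[C@@H]([C@@H](C)CB3C4CCCC3CCC4)[C@H]2[C@@H]1[C@@H]1C/C(C)=C\CC[C@](C)(O)[C@H]2O1 | intermediate
23 | triol ((15R)-1-hydroxypropan-2-yl at C14) | C[C@@]1(O)CC[C@@H]([C@@H](C)CO)[C@H]2[C@@H]1[C@@H]1C/C(C)=C\CC[C@](C)(O)[C@H]2O1 | intermediate
24 | hydroxy aldehyde | C[C@@]1(O)CC[C@@H]([C@@H](C)C=O)[C@H]2[C@@H]1[C@@H]1C/C(C)=C\CC[C@](C)(O)[C@H]2O1 | intermediate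
25 | hydroxy acid | C[C@@]1(O)CC[C@@H]([C@@H](C)C(O)=O)[C@H]2[C@@H]1[C@@H]1C/C(C)=C\CC[C@](C)(O)[C@H]2O1 | intermediate
26 | mixed anhydride with 2,4,6-trichlorobenzoic acid | C[C@@]1(O)CC[C@@H]([C@@H](C)C(=O)OC(=O)c3c(Cl)cc(Cl)cc3Cl)[C@H]2[C@@H]1[C@@H]1C/C(C)=C\CC[C@](C)(O)[C@H]2O1 | intermediate
27 | hydroxy ε-lactone (target without the butyryl group) | O[C@]1(C)CC[C@@H]2[C@H]3[C@@H]1[C@@H]1C/C(C)=C\CC[C@](C)(OC(=O)[C@@H]2C)[C@H]3O1 | intermediate
28 | CNP0294597.2, (1S,2S,3S,9S,10R,11R,14R,15R; 6Z) in the numbering above | CCCC(=O)O[C@]1(C)CC[C@@H]2[C@H]3[C@@H]1[C@@H]1C/C(C)=C\CC[C@](C)(OC(=O)[C@@H]2C)[C@H]3O1 | target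

**Step count and risks**

Total steps: 16. Longest linear sequence: 16 (1 → 28; 15 from carvone 3).

Steps most likely to fail:

Step 8 (proposed new method). The copper carbene may insert into the C2–H bond next to the ether oxygen or cyclopropanate an alkene instead of being captured by the hindered bridging oxygen, and the ylide may undergo a [1,2]-shift of C12 instead of the [2,3]-shift. The fallback uses known chemistry, leaves the route at aldol adduct 5 and avoids the bridged ether. Condensation of 5 with TsNHNH2 would give tosylhydrazone F1. Catecholborane, then NaOAc (reduction of the enone hydrazone with 1,3-shift of the double bond through the allyl diazene), would give transposed cyclohexene epoxy alcohol F2, with the alkene at C10=C11 and C12 a methylene. CH2=CHCH2MgBr/CuI would open the epoxide to cyclohexene diol F3. Rh2(OAc)4-catalysed O–H insertion of dimethyl diazomalonate into the less hindered secondary hydroxyl would give malonyl ether F4. Mn(OAc)3·2H2O in AcOH would then effect an oxidative radical cyclisation–lactonisation to γ-lactone methyl ester F5: 5-exo attack of the malonyl radical on C10 on the face of the tether, oxidation of the tertiary C11 radical by trivalent manganese, and capture of the cation by the cis ester. LiOH followed by acidification would return the route to half-acid 17, which is decarboxylated as in step 10.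

Step 3. Retro-aldol cleavage of the potassium aldolate and proton shuffling to the extended dienolate may outrun the cyclisation, and the bicyclic enolate may expel the alkoxide again before it is trapped. The fallback builds the bridge by cycloaddition: carvone 3 would be deprotonated as in step 2 and dienolate 4 silylated with Me3SiCl to trimethylsilyl dienol ether F6, a 2-silyloxy-1,3-diene. A Lewis-acid-catalysed hetero-Diels–Alder reaction of F6 with aldehyde 2 (Eu(fod)3; carbonyl carbon to the nucleophilic diene terminus C1, oxygen to C12, anti to the isopropenyl group, aldehyde substituent endo) would give bicyclic trimethylsilyl enol ether F7. MeLi would release bicyclic lithium enolate F8, and PhNTf2 would convert it into triflate 8.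

Step 15. The hindered tertiary C3 hydroxyl may fail to capture the activated acyl group, so that intermolecular acylation or ketene formation with loss of the C15 configuration takes over. The fallback bypasses acyl activation by an oxidative lactonisation from triol 23: with TEMPO/PhI(OAc)2 in dry CH2Cl2, hydroxy aldehyde 24 would be intercepted by the C3 hydroxyl as seven-membered lactol F9, which the oxoammonium salt would oxidise to lactone 27.

**Further compounds**

F1 | step 8 | tosylhydrazone of 5 | CC1=CC[C@@H](C(C)=C)[C@H]([C@H](O)[C@]2(C)CO2)C1=NNS(=O)(=O)c1ccc(C)cc1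
F2 | step 8 | transposed cyclohexene epoxy alcohol | CC1=C[C@@H]([C@H](O)[C@]2(C)CO2)[C@H](C(C)=C)CC1
F3 | step 8 | cyclohexene diol | CC1=C[C@@H]([C@H](O)[C@@](C)(O)CCC=C)[C@H](C(C)=C)CC1
F4 | step 8 | malonyl ether | CC1=C[C@@H]([C@H](OC(C(=O)OC)C(=O)OC)[C@@](C)(O)CCC=C)[C@H](C(C)=C)CC1
F5 | step 8 | γ-lactone methyl ester (methyl ester of 17) | C[C@]12OC(=O)[C@@]3(C(=O)OC)O[C@H]([C@@](C)(O)CCC=C)[C@H]([C@@H]13)[C@H](C(C)=C)CC2
F6 | step 3 | trimethylsilyl dienol ether of carvone | CC1=CC[C@@H](C(C)=C)C=C1O[Si](C)(C)C
F7 | step 3 | bicyclic trimethylsilyl enol ether | CC1=C(O[Si](C)(C)C)[C@@H]2[C@H](C(C)=C)C[C@H]1O[C@@H]2[C@]3(C)CO3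
F8 | step 3 | bicyclic lithium enolate | CC1=C([O-])[C@@H]2[C@H](C(C)=C)C[C@H]1O[C@@H]2[C@]3(C)CO3.[Li+]
F9 | step 15 | seven-membered lactol | O[C@]1(C)CC[C@@H]2[C@H]3[C@@H]1[C@@H]1C/C(C)=C\CC[C@](C)(OC(O)[C@@H]2C)[C@H]3O1
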